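The constants used here are assumed; what happens was integrated by code.

**Slow clocks.** Slowness is what I have to weigh here: once made, the target drifts on to its isomer, so what stands at the end depends on how the coupling keeps pace with that drift.

in all of them: starting material 20 mM; coupling partner 24.0 mM; time 30 h

| run | temperature |
|---|---|
| Tuesday's | 75 °C |
| Thursday's | 25 °C |
| Monday's | 50 °C |
| Sunday's | 0 °C |

    starting material + coupling partner → target (k1 = 1.1 /M/h, Ea1 = 59.0 kJ/mol)
    starting material ⇌ intermediate (K2 = 1.6, k2 = 0.0087 /h, Ea2 = 105 kJ/mol, ΔH2 = −87.0 kJ/mol)
    coupling partner + intermediate → side product (k3 = 0.64 /M/h, Ea3 = 82.0 kJ/mol)
    2 starting material → self-condensation product (k4 = 0.78 /M/h, Ea4 = 77.0 kJ/mol)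
    target ⇌ isomer of the product (K5 = 12, k5 = 0.049 /h, Ea5 = 106 kJ/mol, ΔH5 = −12.0 kJ/mol)
    intermediate → decomposed reagent (k6 = 0.0029 /h, Ea6 = 105 kJ/mol)
    (constants at 25 °C)

- percentages count the starting material that a species holds: one self-condensation product counts as two
- two of one species on the left: rate k times its square, two consumed each time
- constants are those at 25 °C; use the activation energies and enthalpies for any other temperature

1. the flask that comes out highest in amount of target, in percent of the starting material charged, or "all alike" when all lie within 1.5 percentage points (Tuesday's / Thursday's / Monday's / Sunday's / all alike)
2. target at the end, in percent of the starting material charged, Tuesday's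
3. target at the end, in percent of the starting material charged, Thursday's
4. target at the end, in percent of the starting material charged, Monday's
5. target at the end, in percent of the starting material charged, Sunday's

**The fork.** I follow a molecule of starting material in Thursday's flask, taking each exit as pseudo-first-order at the charged concentrations. It couples at 0.0264 /h, self-condenses at 0.0312 /h and passes to the intermediate at 0.0087 /h, so it leaves at 0.0663 /h in sum. The coupling share is 39.8%: the coupling exit divided by the sum of the exits at the charge.

**The bracket.** Over 30 h this share gives 34.4% of the charge coupled in Thursday's flask. That is my ceiling, with each coupled molecule born at the last moment and still target. For the floor I let them all be born at the first moment and relax towards the isomer with the half-life 13.1 h, which leaves 9.10% as target. To tighten this, I let the starting material leave at the pace 0.0663 /h, the share 39.8% of it become target, and the target be lost at 0.049 /h, leaving out the return from the isomer. The starting material leaves faster than the target is lost, but the coupling exit of 0.0264 /h is slower than that loss, and I commit to 14.2%.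

**The forecast.** The forecast names Thursday's as highest, with 5.9% for Tuesday's, 15% for Thursday's, 5.1% for Monday's and 8% for Sunday's, and it says of Thursday's: “the target is already draining towards its isomer”. Its figure for Thursday's lies above my floor, below my ceiling, and a little higher than my own.

**The result.** The simulation puts Thursday's highest, with 5.75% for Tuesday's, 15.2% for Thursday's, 5.05% for Monday's and 7.94% for Sunday's. Thursday's stands 7.3 percentage points above Sunday's, the next highest, against a margin of 1.5 points, so the forecast's choice is not a near thing.

**Two days.** The neighbour is Thursday's flask left until 2.0 d, with charges and temperature held. The coupling share stays 39.8%, and the same reckoning gives 38.1% coupled and 8.19% as target. That neighbour flask holds 28.8% as isomer and 11.5% as target, which is 40.2% coupled.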